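**Numbering.** Compounds are numbered 1–36 in the order in which they enter the steps; 21 is the Heck precursor, 22 its product and 36 the target.

**Remark on the chemistry.** Eremophilane numbering is used for ring compounds (ring A = C1–C5, C10; ring B = C5–C10; C14 = methyl on C5, C15 = methyl on C4, C11–C13 = isopropenyl on C7), β is the face of the decalin that carries C14, and the same atom labels are used for the acyclic intermediates.

## Analysis of the target

Compound 36 is a cis-fused eremophilane: a 4β,5β-dimethyldecalin (10β-H) with a tiglate on C3 (α), a senecioate on C9 (β), a ketone at C8 and an isopropenyl group on C7 (β). It has six stereocentres; C3, C4, C5 and C10 are contiguous on ring A, C9 is attached to C10, and C7 sits alone on ring B between C6 and the C8 carbonyl. The C4 and C5 methyl groups are cis, H10 is cis to the C5 methyl, O3 is trans to the C4 methyl, and O9 and the isopropenyl group lie on the β-face, so that in the conformer with C14 axial on ring A every other substituent is equatorial. C7 and C9 flank the ketone and are therefore the thermodynamically preferred epimers, whereas C3, C4, C5 and C10 must be set kinetically. The sensitive points are the β,γ-unsaturated ketone (H7 is α to C8 and allylic, so acid or base can epimerise C7 or move the 11,12-alkene into conjugation), the α-acyloxy ketone at C9, and two different enoate esters that must go onto two secondary hydroxyls in a fixed order. The main difficulty is quaternary C5, flanked by C4 and C10, which must be made with the cis ring fusion. The plan rests on the C4–C5 bond: C4 carries a one-carbon substituent and hangs on the C1–C2–C3 chain from C10, and C5 is the methyl-bearing end of a possible 5,6-alkene of ring B. An alkenyl–alkene coupling from C4 to C5 therefore closes ring A on the chain face and leaves a 4(15)-methylene and a 6,7-alkene as handles for C4, C7 and C8.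

## Retrosynthetic reasoning

**C6–H and C7–H.** The isopropenyl ketone is the most fragile part of 36, so it is formed last. Removing the hydrogens at C6 and C7 gives the cross-conjugated dienone 34. Forward, hydride must go to C6 only and the dienolate must be protonated at C7, not C12, from the α-face. That axial protonation gives the equatorial 7β-isopropenyl group, which is also the more stable epimer.

**C7–C11.** Cutting the bond between C7 and the isopropenyl carbon of 34 gives iodoenone 32 and stannane 33; the iodine comes from enone 31. A neutral sp2–sp2 coupling is chosen over an enolate alkenylation or an aldol–dehydration at C7, because those need base on a ketone that is acidic at both C7 and C9.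

**The esters and the C8 carbonyl.** 31 is the senecioate of hydroxy enone 28 with acid 29; 28 comes from silyl ether 27. The C8 carbonyl of 27 is traced to the allylic methylene of 26, which is the tiglate of alcohol 24 with acid chloride 25. The tiglate goes on first because C3–OH is free at that stage; as an ester it also deactivates ring A toward the oxidant. The senecioate goes on after the oxidation so that its allylic methyls never meet the oxidant. Both esters are in place before C7 is created, so no deprotection or acylation touches the finished β,γ-unsaturated ketone.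

**C4–H (C4 stereocentre).** 24 is traced to allylic alcohol 23 by removing H2 from C4–C15, and 23 to bis-silyl ether 22. The forward hydrogenation must deliver hydrogen to C4 from the α-face and must leave the 6,7-alkene alone. A hydroxyl-directed ruthenium catalyst does both: it reduces only alkenes that can chelate through a neighbouring OH. Doing this before the C8 oxidation removes the 4(15)-alkene, whose allylic, oxygen-bearing C3–H would otherwise compete in that oxidation.

**C4–C5 (ring A, key disconnection).** Cutting C4–C5 of 22 and returning a hydrogen to C7 gives alkenyl triflate 21. This is the only bond whose formation creates the quaternary centre, closes a ring and uses an existing stereocentre (C10) one atom away to fix the new one. The forward reaction must be 6-exo, occur on the face of the C1 chain, and eliminate toward C7.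

**Triflate and C15.** 21 comes from methyl ketone 19 by kinetic enolisation at the methyl group, and 19 from Weinreb amide 18 by addition of a methyl nucleophile (C15). Keeping C4 as the amide until ring B is finished avoids a second enolisable ketone earlier on.

**C5=C6 (ring B).** 18 is opened across C5=C6 to diene 17 (ring-closing metathesis forward). The isopropenyl group of 17 comes from methyl ketone 16, this from thioester 15 and imide 14. The thioester is used because a methylcopper reagent converts it to the ketone without touching the C4 Weinreb amide. A direct alkylation of a ring enolate at C10 would be shorter, but it was set aside: it cannot control C10 relative to C3 and gives a deconjugated ketone that readily isomerises.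

**C9–C10.** 14 is the silyl ether of aldol adduct 13, which is cut between C9 and C10 into imide 10 and aldehyde 11. An auxiliary-controlled syn aldol sets both centres at once. The 9,10-syn relationship of the open chain becomes the trans arrangement of O9 and C1 on ring B.

**The C1–C4 chain.** 10 is the imide of acid 7 and auxiliary 8. 7 comes from enoate 6, and 6 from aldehyde 4 and ylide 5 (C10 and C5). 4 is reached through 3 and 2 from lactone 1, which supplies C1–C4 and the C3 stereocentre.

## Alternatives that were turned down

**Alternative 1:** Enzymatic cyclisation of (2E,6E)-farnesyl diphosphate A2 to (+)-aristolochene A1.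
- Disconnection: all ring bonds of the decalin at once.
- Forward key step: a class 1 terpene cyclase ionises A2, closes a ten-membered ring and then the bicycle, shifts a hydride and a methyl group, and loses a proton to give A1.
- For: one step gives the whole carbon skeleton in one enantiomer, with the cis C4/C5 methyls and the C7 side chain. For the skeleton this is far stronger in step economy than the chosen route.
- Against: A1 has no oxygen. C3 is an unactivated methylene with no handle, so the 3α-oxygen needs a site- and face-selective C–H hydroxylation. The 9,10-alkene must become 9β-O, 8-oxo and the 10β-H fusion. As drawn, A1 has the isopropenyl group trans to C14, the opposite of 36, so C7 must be inverted through the ketone with the conjugation risk. The route also depends on access to the enzyme.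
- Comparison: the chosen route is much longer, but it brings O3 from 1 and O9 from the aldol and sets every stereocentre by a controllable reaction.

**Alternative 2:** Anionic oxy-Cope rearrangement of vinyl carbinol A4, a bicyclo[2.2.2]octene in which C3 and C8 are bonded.
- Disconnection: C1–C10 of ring A.
- Forward key step: the alkoxide of A4 undergoes a [3,3] shift that forms C1–C10, breaks C3–C8 and gives cis-decalin A3 with a C3 ketone and a C8 methyl enol ether.
- For: the shift is stereospecific, so the cis fusion and the C4/C5 relationship come from the rigid bicycle. Oxygen arrives at C3 and C8 together, so no allylic C–H oxidation is needed, and the enol ether leads on to C9. On C8/C9 oxygenation it is stronger than the chosen route, and it is probably shorter.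
- Against: the stereochemical load moves into A4 (quaternary bridgehead C5, the C4 methyl, the carbinol with vinyl on the alkene side, all in one enantiomer), which needs an asymmetric cycloaddition or a resolution. The C3 ketone of A3 must be reduced selectively next to an epimerisable C4. C7 and C9 must later be told apart on either side of C8.
- Comparison: the chosen route offers absolute control from a chiral-pool lactone and an auxiliary aldol, and carries O3 as a protected alcohol throughout.

**Alternative 3:** Intramolecular carbonyl-ene closure of aldehyde A6 to carbinol A5.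
- Disconnection: C7–C8 of ring B.
- Forward key step: a mild Lewis acid activates the C8 aldehyde of A6, which bonds to C7 of the prenyl group on C5 while a methyl hydrogen moves to oxygen. This closes ring B and creates the isopropenyl group; oxidation of the C8 carbinol would finish 36.
- For: the β,γ-unsaturated pattern and C7 arise without any enolate at C7. This is stronger than the chosen end game exactly where the chosen route is most exposed, and both esters are already in place.
- Against: A6 must already contain C3, C4, C9, C10 and the quaternary C5, so the hardest part of the problem is left unsolved. The α-acyloxy aldehyde can epimerise at C9 or eliminate. The Lewis acid must pick the aldehyde over two esters. A further oxidation next to C7 is still needed.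
- Comparison: the chosen route creates C5 in the ring-closing event under control from C10, at the price of a longer end game.

Key step: step 15

## Route

Step 1
Reactants: 1 (R)-3-hydroxydihydrofuran-2(3H)-one
Product: 2 (R)-3-(triethylsilyloxy)dihydrofuran-2(3H)-one
Conditions: TESCl, imidazole, CH2Cl2, 0 °C → rt
Reagents that add atoms: chlorotriethylsilane, CC[Si](Cl)(CC)CC
Why: Silylation of the secondary α-hydroxyl with a silyl chloride and imidazole; the stereocentre (future C3) is not touched.

Step 2
Reactants: 2 TES-protected lactone
Product: 3 (R)-4-hydroxy-N-methoxy-N-methyl-2-(triethylsilyloxy)butanamide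
Conditions: MeNHOMe·HCl, Me3Al, CH2Cl2, 0 °C → rt
Reagents that add atoms: N,O-dimethylhydroxylamine hydrochloride, CNOC.Cl
Why: Aluminium amide aminolysis of the lactone (Weinreb amide formation) frees the primary C1 hydroxyl and installs the acyl group that later becomes the C4 methyl ketone.

Step 3
Reactants: 3 hydroxy Weinreb amide
Product: 4 (R)-N-methoxy-N-methyl-4-oxo-2-(triethylsilyloxy)butanamide
Conditions: Dess–Martin periodinane, NaHCO3, CH2Cl2, 0 °C → rt
Reagents that add atoms: none
Why: Buffered, amine-free Dess–Martin oxidation of the primary alcohol should avoid β-elimination of the silyloxy group and relactonisation.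

Step 4
Reactants: 4 aldehyde; 5 benzyl (triphenylphosphoranylidene)acetate
Product: 6 benzyl (R,E)-6-[methoxy(methyl)amino]-6-oxo-5-(triethylsilyloxy)hex-2-enoate
Conditions: CH2Cl2, rt
Reagents that add atoms: none
Why: Wittig olefination with a stabilised, weakly basic ylide adds the carbons that become C10 and C5; the alkene geometry is irrelevant because the double bond is reduced next.

Step 5
Reactants: 6 benzyl enoate
Product: 7 (R)-6-[methoxy(methyl)amino]-6-oxo-5-(triethylsilyloxy)hexanoic acid
Conditions: H2 (1 atm), Pd/C, EtOAc, rt
Reagents that add atoms: none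
Why: Heterogeneous hydrogenation saturates the alkene and hydrogenolyses the benzyl ester in one operation; the TES ether and the amide N–O bond should survive in ethyl acetate at 1 atm.

Step 6
Reactants: 7 acid; 8 (R)-4-benzyloxazolidin-2-one
Product: 10 (R)-4-benzyl-3-{(R)-6-[methoxy(methyl)amino]-6-oxo-5-(triethylsilyloxy)hexanoyl}oxazolidin-2-one, via mixed pivalic anhydride 9 (not isolated)
Conditions: PivCl, Et3N, THF, −20 °C; then 8, LiCl, −20 °C → rt
Reagents that add atoms: none
Why: N-Acylation of the oxazolidinone through the mixed anhydride (LiCl/Et3N protocol) gives the imide needed for the aldol reaction.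

Step 7
Reactants: 10 imide; 11 pent-4-enal
Product: 13 (R)-4-benzyl-3-{(2R,5R)-2-[(S)-1-hydroxypent-4-en-1-yl]-6-[methoxy(methyl)amino]-6-oxo-5-(triethylsilyloxy)hexanoyl}oxazolidin-2-one, via dibutylboron Z-enolate 12 (not isolated)
Conditions: Bu2BOTf, i-Pr2NEt, CH2Cl2, −78 → 0 °C; 11, −78 → 0 °C; then pH 7 buffer, MeOH, H2O2, 0 °C
Reagents that add atoms: none
Why: Evans syn aldol reaction: the Z-boron enolate reacts through a closed chair transition state on the face away from the benzyl group, which sets C10 (R) and C9 (S). This 9,10-syn pair becomes the trans relationship of O9 and C1 on ring B.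

Step 8
Reactants: 13 aldol adduct
Product: 14 the C9 tert-butyldimethylsilyl ether of 13
Conditions: TBSOTf, 2,6-lutidine, CH2Cl2, −78 → 0 °C
Reagents that add atoms: tert-butyldimethylsilyl trifluoromethanesulfonate, CC(C)(C)[Si](C)(C)OS(=O)(=O)C(F)(F)F
Why: Silyl triflate silylation of the hindered secondary alcohol; TBS at O9 is chosen because it outlasts the TES group at O3 and survives the later allylic oxidation.

Step 9
Reactants: 14 silylated imide
Product: 15 S-ethyl (2R,5R)-2-[(S)-1-(tert-butyldimethylsilyloxy)pent-4-en-1-yl]-6-[methoxy(methyl)amino]-6-oxo-5-(triethylsilyloxy)hexanethioate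
Conditions: EtSH, n-BuLi, THF, 0 °C
Reagents that add atoms: ethanethiol, CCS
Why: Thiolate displacement of the oxazolidinone is selective for the activated imide carbonyl over the Weinreb amide and is not basic enough to epimerise C10.

Step 10
Reactants: 15 thioester
Product: 16 (2R,5R,6S)-5-acetyl-6-(tert-butyldimethylsilyloxy)-N-methoxy-N-methyl-2-(triethylsilyloxy)dec-9-enamide
Conditions: Me2CuLi (from MeLi and CuI), Et2O, −78 → −40 °C; aq NH4Cl
Reagents that add atoms: lithium dimethylcuprate, [Li+].C[Cu-]C
Why: Thioester-to-ketone conversion with an organocuprate introduces C14; the Weinreb amide does not react with the cuprate and the ketone is not attacked further.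

Step 11
Reactants: 16 methyl ketone
Product: 17 (2R,5S,6S)-6-(tert-butyldimethylsilyloxy)-N-methoxy-N-methyl-5-(prop-1-en-2-yl)-2-(triethylsilyloxy)dec-9-enamide
Conditions: Zn, CH2Br2, TiCl4, THF; then 16, CH2Cl2, 0 °C → rt
Reagents that add atoms: dibromomethane, BrCBr
Why: Lombardo methylenation is non-basic, so the C10 stereocentre next to the ketone should not epimerise and the β-silyloxy group should not eliminate; the amide is inert.

Step 12
Reactants: 17 diene
Product: 18 (R)-4-[(1S,6S)-6-(tert-butyldimethylsilyloxy)-2-methylcyclohex-2-en-1-yl]-N-methoxy-N-methyl-2-(triethylsilyloxy)butanamide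
Conditions: second-generation Grubbs catalyst (H2IMes)(PCy3)Cl2Ru=CHPh (5 mol%), CH2Cl2, 40 °C
Reagents that add atoms: none
Why: Ring-closing metathesis of the vinyl and isopropenyl groups forms the trisubstituted C5=C6 alkene of a six-membered ring and releases ethylene; no stereocentre is affected.

Step 13
Reactants: 18 Weinreb amide
Product: 19 (R)-5-[(1S,6S)-6-(tert-butyldimethylsilyloxy)-2-methylcyclohex-2-en-1-yl]-3-(triethylsilyloxy)pentan-2-one
Conditions: MeMgBr, THF, −20 → 0 °C
Reagents that add atoms: methylmagnesium bromide, C[Mg]Br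
Why: Weinreb ketone synthesis introduces C15; the chelated tetrahedral intermediate prevents over-addition and the α-silyloxy stereocentre C3 is retained.

Step 14
Reactants: 19 methyl ketone
Product: 21 (R)-5-[(1S,6S)-6-(tert-butyldimethylsilyloxy)-2-methylcyclohex-2-en-1-yl]-3-(triethylsilyloxy)pent-1-en-2-yl trifluoromethanesulfonate, via potassium enolate 20 (not isolated)
Conditions: KN(SiMe3)2, THF, −78 °C; then PhNTf2, −78 → −20 °C
Reagents that add atoms: N-phenylbis(trifluoromethanesulfonimide), O=S(=O)(N(c1ccccc1)S(=O)(=O)C(F)(F)F)C(F)(F)F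
Why: Kinetic deprotonation of an α'-silyloxy methyl ketone occurs at the unhindered methyl group, and O-sulfonylation of that enolate gives the terminal enol triflate without touching C3.

Step 15
Reactants: 21 alkenyl triflate
Product: 22 9β-(tert-butyldimethylsilyloxy)-3α-(triethylsilyloxy)-11,12,13-trinor-10βH-eremophila-4(15),6-diene
Conditions: Pd(OAc)2 (10 mol%), PPh3 (40 mol%), Et3N, MeCN, 80 °C
Reagents that add atoms: none
Why: Pd(OAc)2 is reduced by PPh3 to zerovalent palladium, which adds oxidatively to the C4–OTf bond; the cationic alkenylpalladium adds syn across the C5=C6 alkene to form C4–C5, a C7 hydrogen is lost by syn β-hydride elimination, and Et3N returns the hydridopalladium triflate to zerovalent palladium. The closest known reaction type is the intramolecular Heck cyclisation of alkenyl triflates onto trisubstituted cyclohexenes, which gives cis-fused bicycles with a quaternary ring-fusion carbon. Ring A closes in the 6-exo-trig mode; the 7-endo alternative would bond C4 to C6 and place palladium on the tertiary C5, and is disfavoured by the tether length and by sterics. The new stereocentre C5 is controlled by C10: the three-atom tether lets the alkenylpalladium reach only the alkene face that carries C1, so C4 and C1 end up cis on ring B and the C5 methyl is cis to H10. The step needs exo regiochemistry, this facial selectivity, and elimination in one direction without later alkene migration. C5 has no hydrogen after insertion, so elimination can only run toward C7 and H10 is never at risk. The triflate leaving group (no halide on palladium) and the amine base should limit re-addition of Pd–H to the new 6,7-alkene. The O9 silyl ether is trans to the tether and lies on the face away from the reacting palladium.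

Step 16
Reactants: 22 bis-silyl ether
Product: 23 9β-(tert-butyldimethylsilyloxy)-11,12,13-trinor-10βH-eremophila-4(15),6-dien-3α-ol
Conditions: pyridinium p-toluenesulfonate (cat.), MeOH/CH2Cl2, 0 °C → rt
Reagents that add atoms: none
Why: Mild acid methanolysis removes the TES ether much faster than the secondary TBS ether, which frees only the allylic C3 hydroxyl.

Step 17
Reactants: 23 allylic alcohol
Product: 24 9β-(tert-butyldimethylsilyloxy)-11,12,13-trinor-10βH-eremophil-6-en-3α-ol (C15 methyl β, H4 α)
Conditions: Ru(OAc)2[(±)-BINAP] (2 mol%), H2 (50 atm), MeOH/CH2Cl2, rt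
Reagents that add atoms: none
Why: Hydroxyl-directed homogeneous hydrogenation: the ruthenium diacetate–diphosphine complex reduces only alkenes that chelate through a neighbouring hydroxyl, so the 4(15)-alkene reacts and the 6,7-alkene is left. Hydrogen is delivered to C4 from the α-face of O3, which is also the face away from the axial C14, so the new methyl is β and cis to C14. The racemic ligand is used because the stereocentre is set by the substrate and the faster-reacting (matched) complex is then always present.

Step 18
Reactants: 24 alcohol; 25 (E)-2-methylbut-2-enoyl chloride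
Product: 26 9β-(tert-butyldimethylsilyloxy)-11,12,13-trinor-10βH-eremophil-6-en-3α-yl (E)-2-methylbut-2-enoate
Conditions: DMAP, pyridine, CH2Cl2, 0 °C → rt
Reagents that add atoms: none
Why: DMAP-catalysed acylation of the equatorial secondary alcohol with the acid chloride; the E-configured tiglate is the stable isomer and should not isomerise.

Step 19
Reactants: 26 tiglate
Product: 27 9β-(tert-butyldimethylsilyloxy)-8-oxo-11,12,13-trinor-10βH-eremophil-6-en-3α-yl (E)-2-methylbut-2-enoate
Conditions: Rh2(cap)4 (1 mol%), t-BuOOH (70% aq), 1,2-dichloroethane, 40 °C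
Reagents that add atoms: tert-butyl hydroperoxide, CC(C)(C)OO
Why: Dirhodium caprolactamate-catalysed allylic oxidation with tert-butyl hydroperoxide: C8 is the only allylic CH2 of the 6,7-alkene (C5 is quaternary), and trapping of the allyl radical at C8 rather than at the neopentyl C6 gives the enone. The tiglate methyls sit on an electron-poor alkene and should be much less reactive.

Step 20
Reactants: 27 silyloxy enone
Product: 28 9β-hydroxy-8-oxo-11,12,13-trinor-10βH-eremophil-6-en-3α-yl (E)-2-methylbut-2-enoate
Conditions: HF·pyridine, pyridine, THF, 0 °C → rt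
Reagents that add atoms: none
Why: Buffered fluoride desilylation frees the C9 hydroxyl without touching the tiglate or enolising the ketone; O9 stays in the equatorial β-position.

Step 21
Reactants: 28 hydroxy enone; 29 3-methylbut-2-enoic acid
Product: 31 9β-(3-methylbut-2-enoyloxy)-8-oxo-11,12,13-trinor-10βH-eremophil-6-en-3α-yl (E)-2-methylbut-2-enoate, via O-acylisourea 30 (not isolated)
Conditions: DCC, DMAP (cat.), CH2Cl2, 0 °C → rt
Reagents that add atoms: none
Why: Steglich esterification with the free acid avoids the vinylketene pathway of the acid chloride and amine, which would deconjugate the senecioate.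

Step 22
Reactants: 31 enone diester
Product: 32 7-iodo-9β-(3-methylbut-2-enoyloxy)-8-oxo-11,12,13-trinor-10βH-eremophil-6-en-3α-yl (E)-2-methylbut-2-enoate
Conditions: I2, pyridine, CH2Cl2, rt
Reagents that add atoms: iodine, II
Why: α-Iodination of the enone by conjugate addition of pyridine, iodination of the enolate and elimination; this works on cyclohexenones with a quaternary γ-carbon, and pyridine is too weak a base to disturb C9.

Step 23
Reactants: 32 iodoenone; 33 tributyl(prop-1-en-2-yl)stannane
Product: 34 9β-(3-methylbut-2-enoyloxy)-8-oxo-10βH-eremophila-6,11-dien-3α-yl (E)-2-methylbut-2-enoate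
Conditions: Pd2(dba)3, AsPh3, CuI, N-methylpyrrolidinone, rt → 40 °C
Reagents that add atoms: none
Why: Stille coupling of an α-iodoenone with an alkenylstannane under neutral conditions forms C7–C11 and leaves both esters and the C9 stereocentre intact.

Step 24
Reactants: 34 dienone
Product: 36 9β-(3-methylbut-2-enoyloxy)-8-oxo-10βH-eremophil-11-en-3α-yl (E)-2-methylbut-2-enoate (7β-isopropenyl), via copper enolate 35 (not isolated)
Conditions: [(Ph3P)CuH]6, toluene, rt; then aq NH4Cl, 0 °C
Reagents that add atoms: none
Why: Copper hydride conjugate reduction delivers hydride to C6 of the enone much faster than to the two hindered enoate esters. Kinetic protonation of the dienolate at the α-carbon C7 from the α-face (axial) places the isopropenyl group equatorial (β); this is also the more stable C7 epimer, because the other one would put the isopropenyl group syn-axial to C4.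

## Compound list

1 | (R)-3-hydroxydihydrofuran-2(3H)-one | O[C@@H]1CCOC1=O | starting material
2 | (R)-3-(triethylsilyloxy)dihydrofuran-2(3H)-one | CC[Si](CC)(CC)O[C@@H]1CCOC1=O | intermediate
3 | (R)-4-hydroxy-N-methoxy-N-methyl-2-(triethylsilyloxy)butanamide | CON(C)C(=O)[C@H](O[Si](CC)(CC)CC)CCO | intermediate
4 | (R)-N-methoxy-N-methyl-4-oxo-2-(triethylsilyloxy)butanamide | CON(C)C(=O)[C@H](O[Si](CC)(CC)CC)CC=O | intermediate
5 | benzyl (triphenylphosphoranylidene)acetate | O=C(OCc1ccccc1)C=P(c1ccccc1)(c1ccccc1)c1ccccc1 | starting material
6 | benzyl (R,E)-6-[methoxy(methyl)amino]-6-oxo-5-(triethylsilyloxy)hex-2-enoate | CON(C)C(=O)[C@H](O[Si](CC)(CC)CC)C/C=C/C(=O)OCc1ccccc1 | intermediate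
7 | (R)-6-[methoxy(methyl)amino]-6-oxo-5-(triethylsilyloxy)hexanoic acid | CON(C)C(=O)[C@H](O[Si](CC)(CC)CC)CCCC(=O)O | intermediate
8 | (R)-4-benzyloxazolidin-2-one | O=C1OC[C@@H](Cc2ccccc2)N1 | starting material
9 | mixed anhydride of 7 with pivalic acid | CON(C)C(=O)[C@H](O[Si](CC)(CC)CC)CCCC(=O)OC(=O)C(C)(C)C | intermediate
10 | (R)-4-benzyl-3-{(R)-6-[methoxy(methyl)amino]-6-oxo-5-(triethylsilyloxy)hexanoyl}oxazolidin-2-one | CON(C)C(=O)[C@H](O[Si](CC)(CC)CC)CCCC(=O)N1C(=O)OC[C@H]1Cc1ccccc1 | intermediate
11 | pent-4-enal | C=CCCC=O | starting material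
12 | dibutylboron (Z)-enolate of 10 | CON(C)C(=O)[C@H](O[Si](CC)(CC)CC)CC/C=C(\OB(CCCC)CCCC)N1C(=O)OC[C@H]1Cc1ccccc1 | intermediate
13 | (R)-4-benzyl-3-{(2R,5R)-2-[(S)-1-hydroxypent-4-en-1-yl]-6-[methoxy(methyl)amino]-6-oxo-5-(triethylsilyloxy)hexanoyl}oxazolidin-2-one | CON(C)C(=O)[C@H](O[Si](CC)(CC)CC)CC[C@H]([C@@H](O)CCC=C)C(=O)N1C(=O)OC[C@H]1Cc1ccccc1 | intermediate
14 | (R)-4-benzyl-3-{(2R,5R)-2-[(S)-1-(tert-butyldimethylsilyloxy)pent-4-en-1-yl]-6-[methoxy(methyl)amino]-6-oxo-5-(triethylsilyloxy)hexanoyl}oxazolidin-2-one | CON(C)C(=O)[C@H](O[Si](CC)(CC)CC)CC[C@H]([C@@H](O[Si](C)(C)C(C)(C)C)CCC=C)C(=O)N1C(=O)OC[C@H]1Cc1ccccc1 | intermediate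
15 | S-ethyl (2R,5R)-2-[(S)-1-(tert-butyldimethylsilyloxy)pent-4-en-1-yl]-6-[methoxy(methyl)amino]-6-oxo-5-(triethylsilyloxy)hexanethioate | CON(C)C(=O)[C@H](O[Si](CC)(CC)CC)CC[C@H]([C@@H](O[Si](C)(C)C(C)(C)C)CCC=C)C(=O)SCC | intermediate
16 | (2R,5R,6S)-5-acetyl-6-(tert-butyldimethylsilyloxy)-N-methoxy-N-methyl-2-(triethylsilyloxy)dec-9-enamide | CON(C)C(=O)[C@H](O[Si](CC)(CC)CC)CC[C@H]([C@@H](O[Si](C)(C)C(C)(C)C)CCC=C)C(C)=O | intermediate
17 | (2R,5S,6S)-6-(tert-butyldimethylsilyloxy)-N-methoxy-N-methyl-5-(prop-1-en-2-yl)-2-(triethylsilyloxy)dec-9-enamide | CON(C)C(=O)[C@H](O[Si](CC)(CC)CC)CC[C@H]([C@@H](O[Si](C)(C)C(C)(C)C)CCC=C)C(C)=C | intermediate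
18 | (R)-4-[(1S,6S)-6-(tert-butyldimethylsilyloxy)-2-methylcyclohex-2-en-1-yl]-N-methoxy-N-methyl-2-(triethylsilyloxy)butanamide | CON(C)C(=O)[C@H](O[Si](CC)(CC)CC)CC[C@H]1C(C)=CCC[C@@H]1O[Si](C)(C)C(C)(C)C | intermediate
19 | (R)-5-[(1S,6S)-6-(tert-butyldimethylsilyloxy)-2-methylcyclohex-2-en-1-yl]-3-(triethylsilyloxy)pentan-2-one | CC(=O)[C@H](O[Si](CC)(CC)CC)CC[C@H]1C(C)=CCC[C@@H]1O[Si](C)(C)C(C)(C)C | intermediate
20 | potassium enolate of 19 (C4=C15 enolate) | [K+].C=C([O-])[C@H](O[Si](CC)(CC)CC)CC[C@H]1C(C)=CCC[C@@H]1O[Si](C)(C)C(C)(C)C | intermediate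
21 | (R)-5-[(1S,6S)-6-(tert-butyldimethylsilyloxy)-2-methylcyclohex-2-en-1-yl]-3-(triethylsilyloxy)pent-1-en-2-yl trifluoromethanesulfonate | C=C(OS(=O)(=O)C(F)(F)F)[C@H](O[Si](CC)(CC)CC)CC[C@H]1C(C)=CCC[C@@H]1O[Si](C)(C)C(C)(C)C | intermediate
22 | 9β-(tert-butyldimethylsilyloxy)-3α-(triethylsilyloxy)-11,12,13-trinor-10βH-eremophila-4(15),6-diene (cis-fused, C14 β) | C1=C[C@@]2(C)[C@H](CC[C@@H](O[Si](CC)(CC)CC)C2=C)[C@@H](O[Si](C)(C)C(C)(C)C)C1 | intermediate
23 | 9β-(tert-butyldimethylsilyloxy)-11,12,13-trinor-10βH-eremophila-4(15),6-dien-3α-ol | C1=C[C@@]2(C)[C@H](CC[C@@H](O)C2=C)[C@@H](O[Si](C)(C)C(C)(C)C)C1 | intermediate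
24 | 9β-(tert-butyldimethylsilyloxy)-11,12,13-trinor-10βH-eremophil-6-en-3α-ol (C15 β) | C1=C[C@@]2(C)[C@H](CC[C@@H](O)[C@@H]2C)[C@@H](O[Si](C)(C)C(C)(C)C)C1 | intermediate
25 | (E)-2-methylbut-2-enoyl chloride (tigloyl chloride) | C/C=C(\C)C(Cl)=O | starting material
26 | 9β-(tert-butyldimethylsilyloxy)-11,12,13-trinor-10βH-eremophil-6-en-3α-yl (E)-2-methylbut-2-enoate | C1=C[C@@]2(C)[C@H](CC[C@@H](OC(=O)/C(C)=C/C)[C@@H]2C)[C@@H](O[Si](C)(C)C(C)(C)C)C1 | intermediate
27 | 9β-(tert-butyldimethylsilyloxy)-8-oxo-11,12,13-trinor-10βH-eremophil-6-en-3α-yl (E)-2-methylbut-2-enoate | C1=C[C@@]2(C)[C@H](CC[C@@H](OC(=O)/C(C)=C/C)[C@@H]2C)[C@@H](O[Si](C)(C)C(C)(C)C)C1=O | intermediate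
28 | 9β-hydroxy-8-oxo-11,12,13-trinor-10βH-eremophil-6-en-3α-yl (E)-2-methylbut-2-enoate | C1=C[C@@]2(C)[C@H](CC[C@@H](OC(=O)/C(C)=C/C)[C@@H]2C)[C@@H](O)C1=O | intermediate
29 | 3-methylbut-2-enoic acid | CC(C)=CC(=O)O | starting material
30 | O-(3-methylbut-2-enoyl)-N,N'-dicyclohexylisourea | CC(C)=CC(=O)OC(=NC1CCCCC1)NC1CCCCC1 | intermediate
31 | 9β-(3-methylbut-2-enoyloxy)-8-oxo-11,12,13-trinor-10βH-eremophil-6-en-3α-yl (E)-2-methylbut-2-enoate | C1=C[C@@]2(C)[C@H](CC[C@@H](OC(=O)/C(C)=C/C)[C@@H]2C)[C@@H](OC(=O)C=C(C)C)C1=O | intermediate
32 | 7-iodo-9β-(3-methylbut-2-enoyloxy)-8-oxo-11,12,13-trinor-10βH-eremophil-6-en-3α-yl (E)-2-methylbut-2-enoate | IC1=C[C@@]2(C)[C@H](CC[C@@H](OC(=O)/C(C)=C/C)[C@@H]2C)[C@@H](OC(=O)C=C(C)C)C1=O | intermediate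
33 | tributyl(prop-1-en-2-yl)stannane | C=C(C)[Sn](CCCC)(CCCC)CCCC | starting material
34 | 9β-(3-methylbut-2-enoyloxy)-8-oxo-10βH-eremophila-6,11-dien-3α-yl (E)-2-methylbut-2-enoate | C=C(C)C1=C[C@@]2(C)[C@H](CC[C@@H](OC(=O)/C(C)=C/C)[C@@H]2C)[C@@H](OC(=O)C=C(C)C)C1=O | intermediate
35 | copper C7=C8 enolate from 34 (phosphine ligands not drawn) | C=C(C)C=1C[C@@]2(C)[C@H](CC[C@@H](OC(=O)/C(C)=C/C)[C@@H]2C)[C@@H](OC(=O)C=C(C)C)C=1O[Cu] | intermediate
36 | 9β-(3-methylbut-2-enoyloxy)-8-oxo-10βH-eremophil-11-en-3α-yl (E)-2-methylbut-2-enoate (CNP0375730.1) | C=C(C)[C@H]1C[C@@]2(C)[C@H](CC[C@@H](OC(=O)/C(C)=C/C)[C@@H]2C)[C@@H](OC(=O)C=C(C)C)C1=O | target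

## Step count and least certain steps

Total: 24 steps. Longest linear sequence: 24 steps (1 → 36); 5, 8, 11, 25, 29 and 33 are purchased.

**Step 15 (key step).** The most likely failure is re-addition of the hydridopalladium species to the new 6,7-alkene, followed by migration of the double bond toward C8 and C9. A second possibility is slow insertion into the hindered trisubstituted alkene, so that reduction or hydrolysis of the triflate wins. The fallback generates the same C4 alkenylpalladium without oxidative addition or base. It sets out from 21: elimination of triflate with LiN(i-Pr)2 in THF at −78 °C gives (R)-3-(triethylsilyloxy)-5-[(1S,6S)-6-(tert-butyldimethylsilyloxy)-2-methylcyclohex-2-en-1-yl]pent-1-yne F1. Palladium-catalysed Alder-ene cycloisomerisation of this 1,7-enyne (Pd2(dba)3·CHCl3, PPh3, AcOH, benzene, 60 °C) then proceeds by hydropalladation of the alkyne at C4, the same 6-exo insertion and β-hydride elimination toward C7. It returns to the route at 22.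

**Step 17.** The hindered 4(15)-alkene next to quaternary C5 may coordinate too slowly. The ruthenium hydride may instead isomerise the allylic alcohol to the C3 ketone. A more active catalyst would start to reduce the 6,7-alkene. The fallback postpones the hydrogenation until ring B is electron-poor. It sets out from 23: acetylation (Ac2O, pyridine, DMAP) gives 9β-(tert-butyldimethylsilyloxy)-11,12,13-trinor-10βH-eremophila-4(15),6-dien-3α-yl acetate F2, whose C3–H is deactivated. Allylic oxidation as in step 19 gives the 8-oxo acetate F3. Methanolysis (K2CO3, MeOH, 0 °C) gives 9β-(tert-butyldimethylsilyloxy)-3α-hydroxy-11,12,13-trinor-10βH-eremophila-4(15),6-dien-8-one F4. Hydroxyl-directed hydrogenation with [Ir(cod)(PCy3)(py)]PF6 and H2 in CH2Cl2 gives 9β-(tert-butyldimethylsilyloxy)-3α-hydroxy-11,12,13-trinor-10βH-eremophil-6-en-8-one F5. Acylation with 25 returns to the route at 27.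

**Step 19.** The radical chain may not be site-specific: oxygen may enter at C6 with transposition of the alkene, the tiglate methyls may be attacked, or the reaction may stall on the hindered methylene. The fallback uses a π-allylpalladium instead of a radical. It sets out from 26: Pd(OAc)2, p-benzoquinone and AcOH at 50 °C should give the 8-acetoxy-6-ene F6 by attack of acetate on the less hindered C8 terminus. Mild methanolysis (K2CO3, MeOH, 0 °C; the unhindered acetate before the conjugated tiglate) gives the 8-hydroxy-6-ene F7. Oxidation of the allylic alcohol with MnO2 returns to the route at 27.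

**Step 24.** Protonation of the dienolate may occur from the β-face (wrong C7 epimer) or at C12, or the product may drift into conjugation during work-up; slow reduction of the tiglate is a further risk. The fallback separates hydride delivery from protonation. It sets out from 34: 1,4-hydrosilylation (RhCl(PPh3)3 cat., Et3SiH, benzene, 50 °C) gives the isolable triethylsilyl dienol ether F8. Protodesilylation under buffered fluoride (HF·pyridine, pyridine, THF, −20 °C), with a small proton donor, then returns to the route at 36.

**Step 14.** Enolisation may occur toward C3, which would give the internal triflate and loss of configuration at C3, or the base may induce silyl migration. The fallback avoids enolate chemistry. It sets out from 19: condensation with N2H4·H2O (Et3N, EtOH) gives the hydrazone F9. Barton vinyl iodide synthesis (I2, 1,1,3,3-tetramethylguanidine, Et2O, 0 °C) gives the 2-iodoalkene F10. Heck cyclisation of the iodide (Pd(OAc)2, PPh3, Ag2CO3, MeCN, 80 °C) returns to the route at 22.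

## Further compounds

F1 | step 15 | (R)-3-(triethylsilyloxy)-5-[(1S,6S)-6-(tert-butyldimethylsilyloxy)-2-methylcyclohex-2-en-1-yl]pent-1-yne | C#C[C@H](O[Si](CC)(CC)CC)CC[C@H]1C(C)=CCC[C@@H]1O[Si](C)(C)C(C)(C)C
F2 | step 17 | 9β-(tert-butyldimethylsilyloxy)-11,12,13-trinor-10βH-eremophila-4(15),6-dien-3α-yl acetate | C1=C[C@@]2(C)[C@H](CC[C@@H](OC(C)=O)C2=C)[C@@H](O[Si](C)(C)C(C)(C)C)C1
F3 | step 17 | 9β-(tert-butyldimethylsilyloxy)-8-oxo-11,12,13-trinor-10βH-eremophila-4(15),6-dien-3α-yl acetate | C1=C[C@@]2(C)[C@H](CC[C@@H](OC(C)=O)C2=C)[C@@H](O[Si](C)(C)C(C)(C)C)C1=O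
F4 | step 17 | 9β-(tert-butyldimethylsilyloxy)-3α-hydroxy-11,12,13-trinor-10βH-eremophila-4(15),6-dien-8-one | C1=C[C@@]2(C)[C@H](CC[C@@H](O)C2=C)[C@@H](O[Si](C)(C)C(C)(C)C)C1=O
F5 | step 17 | 9β-(tert-butyldimethylsilyloxy)-3α-hydroxy-11,12,13-trinor-10βH-eremophil-6-en-8-one | C1=C[C@@]2(C)[C@H](CC[C@@H](O)[C@@H]2C)[C@@H](O[Si](C)(C)C(C)(C)C)C1=O
F6 | step 19 | 8-acetoxy-9β-(tert-butyldimethylsilyloxy)-11,12,13-trinor-10βH-eremophil-6-en-3α-yl (E)-2-methylbut-2-enoate (C8 configuration not defined) | C1=C[C@@]2(C)[C@H](CC[C@@H](OC(=O)/C(C)=C/C)[C@@H]2C)[C@@H](O[Si](C)(C)C(C)(C)C)C1OC(C)=O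
F7 | step 19 | 9β-(tert-butyldimethylsilyloxy)-8-hydroxy-11,12,13-trinor-10βH-eremophil-6-en-3α-yl (E)-2-methylbut-2-enoate (C8 configuration not defined) | C1=C[C@@]2(C)[C@H](CC[C@@H](OC(=O)/C(C)=C/C)[C@@H]2C)[C@@H](O[Si](C)(C)C(C)(C)C)C1O
F8 | step 24 | 9β-(3-methylbut-2-enoyloxy)-8-(triethylsilyloxy)-10βH-eremophila-7,11-dien-3α-yl (E)-2-methylbut-2-enoate | C=C(C)C=1C[C@@]2(C)[C@H](CC[C@@H](OC(=O)/C(C)=C/C)[C@@H]2C)[C@@H](OC(=O)C=C(C)C)C=1O[Si](CC)(CC)CC
F9 | step 14 | hydrazone of 19 | CC(=NN)[C@H](O[Si](CC)(CC)CC)CC[C@H]1C(C)=CCC[C@@H]1O[Si](C)(C)C(C)(C)C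
F10 | step 14 | (R)-2-iodo-3-(triethylsilyloxy)-5-[(1S,6S)-6-(tert-butyldimethylsilyloxy)-2-methylcyclohex-2-en-1-yl]pent-1-ene | C=C(I)[C@H](O[Si](CC)(CC)CC)CC[C@H]1C(C)=CCC[C@@H]1O[Si](C)(C)C(C)(C)C
A1 | alternative 1 | (+)-aristolochene (eremophila-9,11-diene) | C=C(C)[C@@H]1C[C@@]2(C)C(CCC[C@@H]2C)=CC1
A2 | alternative 1 | (2E,6E)-farnesyl diphosphate | CC(C)=CCC/C(C)=C/CC/C(C)=C/COP(=O)(O)OP(=O)(O)O
A3 | alternative 2 | cis-fused 4,5-dimethyldecalin with C3 ketone and C8 methyl enol ether | C1C[C@@]2(C)[C@H](CCC(=O)[C@@H]2C)C=C1OC
A4 | alternative 2 | 1-methoxy-3,4-dimethyl-2-vinylbicyclo[2.2.2]oct-5-en-2-ol (C3–C8 bonded; vinyl on the alkene side) | C=C[C@]1(O)[C@H](C)[C@@]2(C)CC[C@]1(OC)C=C2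
A5 | alternative 3 | C8 carbinol of the target | C=C(C)[C@H]1C[C@@]2(C)[C@H](CC[C@@H](OC(=O)/C(C)=C/C)[C@@H]2C)[C@@H](OC(=O)C=C(C)C)[C@@H]1O
A6 | alternative 3 | ring A aldehyde with a prenyl group on C5 and the C9 senecioate | CC(C)=CC[C@@]2(C)[C@H](CC[C@@H](OC(=O)/C(C)=C/C)[C@@H]2C)[C@@H](OC(=O)C=C(C)C)C=O
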